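The runs were generated by integration on assumed constants; the scatter is artificial.

In a one-step world the reagent would meet substrate and nothing else, and a charge of 1.00 equiv would consume the substrate. The dusk run, which is the asked flask followed so far, and the earlier noon run show something else.

| setting | dusk | noon | flask |
|---|---|---|---|
| substrate | 1.5 M | 1.5 M | 1.5 M |
| partner | 1.3 equiv | 0.65 equiv | 1.30 equiv |
| reagent | 1 equiv | 1 equiv | 1.00 equiv |
| remark | the very flask that is asked about, followed so far | run made earlier |  |
| time |  |  | 2.5 h |

- dusk (time / min: target / %, substrate / %): 12.0: 41, 49; 20.0: 45, 53; 30.0: 46, 52; 50.0: 46, 52; 90.0: 50, 53; 150: 48, 50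
- noon (time / min: target / %, substrate / %): 0.417: 6, 55; 1.00: 10, 42; 2.00: 18, 38; 3.00: 23, 37; 4.00: 27, 34; 6.00: 33, 36

(each reading ± 1.5 percentage points)

- grey: at 2.5 h take out 90% of the target then present, then wait 80 min
- ochre: change nothing and wait 80 min more
- green: at 2.5 h add substrate, 50.0% of the amount charged, then wait 80 min

- target that was removed still counts
- what was read earlier has a scatter of 1.5 percentage points, one standard deviation
- additions bring no volume worth counting

1. target, in percent of the substrate first charged, at 2.5 h
2. the option that brings most further target ("none" if no option brings more than 2 percentage points) (grey / ochre / green / none)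
3. target present, with what was taken out counted in, in percent of the substrate first charged, after ochre
4. target present, with what was taken out counted in, in percent of the substrate first charged, after green

In noon, substrate falls to 42% by 1.00 min while target reads 10%, so substrate first becomes something unseen. Substrate then stops while target climbs. This reckoning therefore takes reagent as the limiting reagent and keeps a ledger with two entries: reagent that reached substrate, and reagent lost elsewhere.

With reagent at one equivalent, the last readings put the first entry at 64.3% in noon and 48.2% in dusk, although noon carries half the partner. The second entry holds the remainder.

Now freeze [partner]/[substrate] at its charged value. Call the toll, a selectivity factor, the reagent lost per unit reaching substrate, per equivalent of partner. Noon reads 0.853 and dusk reads 0.825, nearly the same.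

The toll from noon sends 47.4% of the flask's reagent to substrate. In dusk, target plus substrate reads 98.0% at 30.0 min, so the readings leave 2.00% of the substrate in neither. This reckoning therefore commits to 47.4% for the flask, slightly below the forecast, and expects no option to pass 2 percentage points.

The forecast gives 48% now, best option none, 48% after ochre and 48% after green: “This is a spent-reagent stall, not an equilibrium.”

The flask gives 48.5%, and best option none. Each option adds 0.038 points, leaving 48.5% after ochre and 48.5% after green.

    substrate + reagent → open intermediate (k = 0.0280 L mol⁻¹ s⁻¹)
    reagent + partner → second intermediate (k = 0.0210 L mol⁻¹ s⁻¹)
    open intermediate + second intermediate → target (k = 0.0120 L mol⁻¹ s⁻¹)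
    reagent + target → over-reaction product (k = 0.00270 L mol⁻¹ s⁻¹)

At 150 min the flask holds reagent at 0% and substrate at 51%, so 49.0% was consumed, against 47.4% from the toll. In the neighbouring flask, partner is cut to 0.780 equiv, and the same toll of 0.853 sends 60.0% of the reagent to substrate and 40.0% to the partner side. The neighbouring flask ends with reagent at 0% and substrate at 39%, so 61.0% was consumed. Each target takes one of each intermediate in the scheme, and the neighbouring flask holds target at 38.8%, near the smaller entry, with open intermediate at 21.4%.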